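(The earlier runs and the new flask were generated by integration from invented constants; noise was put on by code.)

all flasks: L 13 mM (held)

| run | D | remark | time |
|---|---|---|---|
| alpha | 48 mM | run made earlier |  |
| flask | 32 mM |  | 4.0 h |
alpha run (percent of the D charged)

| time / min | X / % | D / % |
|---|---|---|
| 6.00 | 4.9 | 86.0 |
| 10.0 | 9.2 | 74.0 |
| 20.0 | 15.4 | 57.6 |
| 40.0 | 20.4 | 36.1 |
| 80.0 | 18.9 | 19.8 |

(standard deviation of a reading: 1 percentage point)
- the earlier runs were read with a standard deviation of 1 percentage point
- at the start none of L is in solution
- Z is what L becomes in solution
- north: doubling the transfer coefficient of L, all else as stated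
- south-east: doubling the saturation concentration of L, all else as stated
1. amount of X at 4.0 h, in percent of the D charged
2. concentration of Z in solution at 2.0 h, in percent of saturation
3. the change that raises the amount of X at 4.0 h, in percent of the D charged most ("none" if none brings more than 2 percentage points) (north / south-east / none)
4. amount of X at 4.0 h, in percent of the D charged, after south-east

Start with a subtraction: count whatever in the alpha run is neither D nor X as a side product. Then work with fractions left. D already falls at 0.0251 min⁻¹ over the first 6.00 min, so assume that Z stands at its saturation of 13 mM from the start. Each step is then pseudo-first-order, and percentages from alpha serve the 32 mM flask as well.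

Let a be the rate constant of D to X, k of D to the side product, and b of X back to D. The first 10.0 min of alpha give a + k = 0.0301 min⁻¹. The side product's gain from 20.0 min to 40.0 min, over the mean D, gives k = 0.0176 min⁻¹, so a = 0.0125 min⁻¹. The slope of X over the last interval gives b = 0.0197 min⁻¹.

Now climb the ladder. Take Z as filled first, before the first reading. The two remaining rates sum to a + b + k and multiply to bk. The faster is 0.0414 min⁻¹. The slower is the tail rate λ, 0.00837 min⁻¹, a half-life of 82.8 min. On the tail, X and D fall together, and X is a/(λf − λ) times e^(−λt), with λf the faster rate. That gives 5.07% at 4.0 h. With Z taken as full, I expect Z at saturation at 2.0 h and little from north. In my reckoning south-east doubles a, slows the tail to 0.00618 min⁻¹, and gives 11.4%. My choice is south-east, with a gain of 6.3 percentage points, more than the 2 points asked.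

The forecast, which differs from my reckoning on the best change and on X after south-east, gave X 6% at 4.0 h, Z at 92% of saturation at 2.0 h, best change none, and X 2.5% after south-east, holding that "Doubling saturation speeds X loss".

The flask gives X 7.78% at 4.0 h, Z at 100% of saturation at 2.0 h, best change south-east (gain from north 0.064 points, from south-east 8.3 points), and X 16.0% after south-east.

    L ⇌ Z, rate k1*(csat - [Z]) (kL = 0.860 min⁻¹)
    D + Z ⇌ X (K = 68.0 M⁻¹, k = 1.00 M⁻¹ min⁻¹)
    D → G (k = 0.0180 min⁻¹)

In this flask, the relaxation half-life of D + Z and X by that step alone, 0.395 h, and the half-life of D by the step to G, 0.64 h, are both short against 4.0 h. Up to 4.0 h the net turnover in this flask is 87.5% of the D charged to G, against 7.78% to X. X in this flask falls from 2.0 h to 4.0 h at 0.00661 min⁻¹, against my λ of 0.00837 min⁻¹.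

Carry on to the same flask read at 15 h: λ takes 7.78% down to 0.0310%, and the computed flask holds 0.0872%.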